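**Retrosynthetic overview**
- Target ⇒ last-step peracid epoxidation of the 1(10)-E olefin; the C8 ester comes from (S)-2-methylbutanoic acid (asymmetric hydrogenation of tiglic acid); C13 comes from lactone aminomethylation/elimination.
- Ten-membered carbocycle ⇒ intramolecular Nozaki–Hiyama–Kishi closure of C3–C4 (Z-vinyl iodide + aldehyde), then oxidation and CBS reduction to fix C3.
- γ-Lactone ⇒ oxidative lactonisation of a C6/C12 diol; Z-iodoalkene ⇒ propargylic alcohol (hydroalumination/iodination); C6 ⇒ Noyori transfer hydrogenation of an ynone.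
- Acyclic chain ⇒ Negishi carboalumination/ethylene oxide (E-C1=C10, C2–C3), alkynyl opening of an epoxy ester (C9–C10), Fráter–Seebach allylation (C7), ketoreductase reduction of ethyl 4-chloro-3-oxobutanoate (C8).
- Ring order: γ-lactone first, carbocycle second, oxirane last.

Assumption: an S-selective NADPH-dependent ketoreductase that accepts isopropanol is taken from a commercial screening panel; locants C1–C15 are the germacranolide locants of the target (C12 lactone carbonyl, C13 exocyclic CH2, C14 methyl on C10, C15 CH2OH on C4).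

Abbreviations: TMS = trimethylsilyl, TBS = tert-butyldimethylsilyl, TES = triethylsilyl, TBDPS = tert-butyldiphenylsilyl, PMB = 4-methoxybenzyl; "TBSO" and the like denote the corresponding ether substituent.

**Route**

Step 1
Reactants: 1 (2E)-2-methylbut-2-enoic acid (tiglic acid)
Product: 2 (2S)-2-methylbutanoic acid
Conditions: H2 (4 atm), Ru(OAc)2[(S)-H8-BINAP] (0.5 mol%), MeOH, 20 °C
Reagents that add atoms: none
Why: Carboxylate-directed asymmetric hydrogenation of an α,β-unsaturated acid (Noyori–Takaya type) adds H2 to one enantioface and sets the (S) centre of the side-chain acid, the first stereocentre made in the synthesis.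

Step 2
Reactants: 3 prop-2-yn-1-ol
Product: 4 tert-butyl(diphenyl)(prop-2-yn-1-yloxy)silane
Conditions: TBDPSCl, imidazole, CH2Cl2, 0 °C to rt
Reagents that add atoms: tert-butyl(chloro)diphenylsilane, CC(C)(C)[Si](Cl)(c1ccccc1)c1ccccc1
Why: Imidazole-promoted silyl ether formation masks the future C15 hydroxyl with a group that survives every later acidic desilylation.

Step 3
Reactants: 5 ethyl 4-chloro-3-oxobutanoate
Product: 6 ethyl (3S)-4-chloro-3-hydroxybutanoate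
Conditions: ketoreductase (S-selective, NADPH-dependent), NADP+ (cat.), isopropanol, phosphate buffer pH 7, 30 °C
Reagents that add atoms: none
Why: Enzymatic asymmetric ketone reduction, in which the ketoreductase passes hydride from NADPH (recycled by isopropanol) to one face of the β-keto ester, sets C8 as the (S)-chlorohydrin in very high ee.

Step 4
Reactants: 6 ethyl (3S)-4-chloro-3-hydroxybutanoate
Product: 7 ethyl 2-[(2S)-oxiran-2-yl]acetate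
Conditions: Ag2O, 1,2-dimethoxyethane, 60 °C
Reagents that add atoms: none
Why: Silver-assisted intramolecular Williamson etherification closes the terminal epoxide without a base strong enough to cause β-elimination, and C8 is not touched.

Step 5
Reactants: 7 ethyl 2-[(2S)-oxiran-2-yl]acetate
Product: 8 ethyl (3R)-3-hydroxy-6-(trimethylsilyl)hex-5-ynoate
Conditions: Me3SiC≡CH, n-BuLi, THF, −78 °C; BF3·OEt2; then 7, −78 °C
Reagents that add atoms: ethynyl(trimethyl)silane, C#C[Si](C)(C)C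
Why: Yamaguchi–Hirao alkynylation opens the BF3-activated epoxide by SN2 attack at the unhindered terminal carbon, bringing in C10 and C1 while C8 keeps its configuration.

Step 6
Reactants: 8 ethyl (3R)-3-hydroxy-6-(trimethylsilyl)hex-5-ynoate
Product: 10 ethyl (2R,3R)-3-hydroxy-2-(prop-2-en-1-yl)-6-(trimethylsilyl)hex-5-ynoate, via dilithium dianion 9 (not isolated)
Conditions: LiN(CHMe2)2 (2.2 equiv), THF, −78 to −20 °C; then allyl bromide, DMPU, −78 to −20 °C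
Reagents that add atoms: allyl bromide, C=CCBr
Why: Fráter–Seebach alkylation, in which the chelated alkoxide-enolate is allylated on the face away from the C9 chain, gives the 2,3-anti product and so sets C7.

Step 7
Reactants: 10 ethyl (2R,3R)-3-hydroxy-2-(prop-2-en-1-yl)-6-(trimethylsilyl)hex-5-ynoate
Product: 11 (2S,3R)-2-(prop-2-en-1-yl)-6-(trimethylsilyl)hex-5-yne-1,3-diol
Conditions: LiAlH4, THF, 0 °C
Reagents that add atoms: none
Why: Hydride reduction of the ester gives the 1,3-diol needed for acetal formation, while the silylalkyne and the alkene are inert.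

Step 8
Reactants: 11 (2S,3R)-2-(prop-2-en-1-yl)-6-(trimethylsilyl)hex-5-yne-1,3-diol
Product: 12 (2S,4R,5S)-2-(4-methoxyphenyl)-5-(prop-2-en-1-yl)-4-[3-(trimethylsilyl)prop-2-yn-1-yl]-1,3-dioxane
Conditions: 4-MeOC6H4CH(OMe)2, PPTS (cat.), CH2Cl2, rt
Reagents that add atoms: 1-(dimethoxymethyl)-4-methoxybenzene, COc1ccc(cc1)C(OC)OC
Why: Acid-catalysed transacetalisation gives the six-membered p-methoxybenzylidene acetal under thermodynamic control, so the new acetal centre carries an equatorial aryl group cis to the C8 substituent.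

Step 9
Reactants: 12 (2S,4R,5S)-2-(4-methoxyphenyl)-5-(prop-2-en-1-yl)-4-[3-(trimethylsilyl)prop-2-yn-1-yl]-1,3-dioxane
Product: 14 2-[(2S,4R,5S)-2-(4-methoxyphenyl)-4-(prop-2-yn-1-yl)-1,3-dioxan-5-yl]ethan-1-ol, via aldehyde 13 (not isolated)
Conditions: OsO4 (cat.), NaIO4, 2,6-lutidine, dioxane/H2O, rt; then NaBH4, K2CO3, MeOH, 0 °C to rt
Reagents that add atoms: sodium periodate (oxygen source relayed by OsO4), [Na+].[O-]I(=O)(=O)=O
Why: Lemieux–Johnson oxidative cleavage of the only alkene gives the C12 aldehyde, which NaBH4 reduces while K2CO3/MeOH removes the alkynyl silyl group in the same operation.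

Step 10
Reactants: 14 2-[(2S,4R,5S)-2-(4-methoxyphenyl)-4-(prop-2-yn-1-yl)-1,3-dioxan-5-yl]ethan-1-ol
Product: 15 tert-butyl{2-[(2S,4R,5S)-2-(4-methoxyphenyl)-4-(prop-2-yn-1-yl)-1,3-dioxan-5-yl]ethoxy}dimethylsilane
Conditions: TBSCl, imidazole, CH2Cl2, rt
Reagents that add atoms: tert-butyl(chloro)dimethylsilane, CC(C)(C)[Si](C)(C)Cl
Why: Silyl ether formation protects the C12 hydroxyl until the lactone is made.

Step 11
Reactants: 15 tert-butyl{2-[(2S,4R,5S)-2-(4-methoxyphenyl)-4-(prop-2-yn-1-yl)-1,3-dioxan-5-yl]ethoxy}dimethylsilane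
Product: 16 (2S,3R)-2-[2-(TBSO)ethyl]-3-(PMBO)hex-5-yn-1-ol
Conditions: (Me2CHCH2)2AlH, CH2Cl2, −78 to 0 °C
Reagents that add atoms: none
Why: Regioselective reductive acetal opening, in which the aluminium hydride binds the less hindered primary oxygen and reduces the acetal carbon, leaves the PMB ether on the secondary C8 oxygen and frees the C6 hydroxyl.

Step 12
Reactants: 16 (2S,3R)-2-[2-(TBSO)ethyl]-3-(PMBO)hex-5-yn-1-ol
Product: 17 (2S,3R)-2-[2-(TBSO)ethyl]-3-(PMBO)-1-(TESO)hex-5-yne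
Conditions: Et3SiCl, imidazole, CH2Cl2, 0 °C
Reagents that add atoms: chloro(triethyl)silane, CC[Si](CC)(CC)Cl
Why: Silyl ether formation with the more labile triethylsilyl group allows the C6 hydroxyl to be released later beside two TBS ethers.

Step 13
Reactants: 17 (2S,3R)-2-[2-(TBSO)ethyl]-3-(PMBO)-1-(TESO)hex-5-yne
Product: 20 (3E,6R,7S)-7-[2-(TBSO)ethyl]-6-(PMBO)-4-methyl-8-(TESO)oct-3-en-1-ol, via alkenyldimethylalane 18 (not isolated), via lithium alkenylalanate 19 (not isolated)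
Conditions: AlMe3, (C5H5)2ZrCl2 (0.5 equiv), CH2Cl2, 0 °C to rt; then n-BuLi, THF/hexane, −78 °C; ethylene oxide, −78 to 0 °C
Reagents that add atoms: trimethylaluminium, C[Al](C)C; ethylene oxide, C1CO1
Why: Negishi zirconium-catalysed carboalumination adds methyl and aluminium syn across the terminal alkyne with methyl on the internal carbon, and the derived alanate opens ethylene oxide with retention, giving the E-trisubstituted C1=C10 olefin together with C2 and C3.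

Step 14
Reactants: 20 (3E,6R,7S)-7-[2-(TBSO)ethyl]-6-(PMBO)-4-methyl-8-(TESO)oct-3-en-1-ol
Product: 21 (3E,6R,7S)-1-(TBSO)-7-[2-(TBSO)ethyl]-6-(PMBO)-4-methyl-8-(TESO)oct-3-ene
Conditions: TBSCl, imidazole, CH2Cl2, rt
Reagents that add atoms: tert-butyl(chloro)dimethylsilane, CC(C)(C)[Si](C)(C)Cl
Why: Silyl ether formation protects the C3 hydroxyl until the macrocyclisation.

Step 15
Reactants: 21 (3E,6R,7S)-1-(TBSO)-7-[2-(TBSO)ethyl]-6-(PMBO)-4-methyl-8-(TESO)oct-3-ene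
Product: 22 (2S,3R,5E)-8-(TBSO)-2-[2-(TBSO)ethyl]-3-(PMBO)-5-methyloct-5-en-1-ol
Conditions: PPTS (0.2 equiv), MeOH/CH2Cl2, 0 °C
Reagents that add atoms: none
Why: Selective acid-catalysed methanolysis works because a primary triethylsilyl ether is cleaved far faster than primary TBS ethers.

Step 16
Reactants: 22 (2S,3R,5E)-8-(TBSO)-2-[2-(TBSO)ethyl]-3-(PMBO)-5-methyloct-5-en-1-ol
Product: 23 (2R,3R,5E)-8-(TBSO)-2-[2-(TBSO)ethyl]-3-(PMBO)-5-methyloct-5-enal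
Conditions: Dess–Martin periodinane, NaHCO3, CH2Cl2, 0 °C to rt
Reagents that add atoms: none
Why: Buffered Dess–Martin oxidation gives the C6 aldehyde without epimerising the adjacent C7 centre.

Step 17
Reactants: 23 (2R,3R,5E)-8-(TBSO)-2-[2-(TBSO)ethyl]-3-(PMBO)-5-methyloct-5-enal; 4 tert-butyl(diphenyl)(prop-2-yn-1-yloxy)silane
Product: 25 (4RS,5S,6R,8E)-1-(TBDPSO)-11-(TBSO)-5-[2-(TBSO)ethyl]-6-(PMBO)-8-methylundec-8-en-2-yn-4-ol, via lithium acetylide 24 (not isolated)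
Conditions: 4, n-BuLi, THF, −78 °C; then 23, −78 °C
Reagents that add atoms: none
Why: Acetylide addition to the aldehyde forms the C5–C6 bond and brings in C4, C5 and C15, the carbinol configuration being left uncontrolled because it is erased in the next step.

Step 18
Reactants: 25 (4RS,5S,6R,8E)-1-(TBDPSO)-11-(TBSO)-5-[2-(TBSO)ethyl]-6-(PMBO)-8-methylundec-8-en-2-yn-4-ol
Product: 26 (5R,6R,8E)-1-(TBDPSO)-11-(TBSO)-5-[2-(TBSO)ethyl]-6-(PMBO)-8-methylundec-8-en-2-yn-4-one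
Conditions: Dess–Martin periodinane, NaHCO3, CH2Cl2, 0 °C
Reagents that add atoms: none
Why: Dess–Martin oxidation converges both carbinol epimers to one ynone under non-basic conditions that spare the β-alkoxy ketone.

Step 19
Reactants: 26 (5R,6R,8E)-1-(TBDPSO)-11-(TBSO)-5-[2-(TBSO)ethyl]-6-(PMBO)-8-methylundec-8-en-2-yn-4-one
Product: 27 (4S,5S,6R,8E)-1-(TBDPSO)-11-(TBSO)-5-[2-(TBSO)ethyl]-6-(PMBO)-8-methylundec-8-en-2-yn-4-ol
Conditions: Ru[(S,S)-TsNCH(Ph)CH(Ph)NH](p-cymene) (2 mol%), isopropanol, rt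
Reagents that add atoms: none
Why: Base-free Noyori–Ikariya asymmetric transfer hydrogenation of the ynone is reagent-controlled, the (S,S)-catalyst giving the (S)-propargylic alcohol and so setting C6 with the O6/C11 syn and O6/O8 anti relationships of the target.

Step 20
Reactants: 27 (4S,5S,6R,8E)-1-(TBDPSO)-11-(TBSO)-5-[2-(TBSO)ethyl]-6-(PMBO)-8-methylundec-8-en-2-yn-4-ol
Product: 29 (2Z,4S,5S,6R,8E)-1-(TBDPSO)-11-(TBSO)-5-[2-(TBSO)ethyl]-2-iodo-6-(PMBO)-8-methylundeca-2,8-dien-4-ol, via sodium alkenylalanate 28 (not isolated)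
Conditions: NaAlH2(OCH2CH2OMe)2, THF, 0 °C to rt; EtOAc; then I2, THF, −78 to 0 °C
Reagents that add atoms: iodine, II
Why: Hydroxyl-directed trans-hydroalumination of the propargylic alcohol puts hydride on C5 and aluminium on C4, and iodinolysis with retention gives the Z-iodoalkene with iodine cis to C6, which fixes the ring-olefin geometry.

Step 21
Reactants: 29 (2Z,4S,5S,6R,8E)-1-(TBDPSO)-11-(TBSO)-5-[2-(TBSO)ethyl]-2-iodo-6-(PMBO)-8-methylundeca-2,8-dien-4-ol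
Product: 30 (3E,6R,7S,8S,9Z)-11-(TBDPSO)-7-(2-hydroxyethyl)-10-iodo-6-(PMBO)-4-methylundeca-3,9-diene-1,8-diol
Conditions: CSA (10 mol%), MeOH/CH2Cl2, 0 °C
Reagents that add atoms: none
Why: Acid-catalysed methanolysis removes the two primary TBS ethers while the far more robust TBDPS ether and the PMB ether stay.

Step 22
Reactants: 30 (3E,6R,7S,8S,9Z)-11-(TBDPSO)-7-(2-hydroxyethyl)-10-iodo-6-(PMBO)-4-methylundeca-3,9-diene-1,8-diol
Product: 31 (3E,6R)-6-{(2S,3R)-2-[(1Z)-3-(TBDPSO)-2-iodoprop-1-en-1-yl]-5-oxooxolan-3-yl}-6-(PMBO)-4-methylhex-3-enal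
Conditions: TEMPO (0.3 equiv), PhI(OAc)2 (4 equiv), CH2Cl2, rt
Reagents that add atoms: none
Why: Oxoammonium (TEMPO) oxidation touches only the primary alcohols, so the C12 aldehyde is trapped by the C6 hydroxyl as a lactol and oxidised on to the trans γ-lactone (first ring) while C3 becomes the aldehyde.

Step 23
Reactants: 31 (3E,6R)-6-{(2S,3R)-2-[(1Z)-3-(TBDPSO)-2-iodoprop-1-en-1-yl]-5-oxooxolan-3-yl}-6-(PMBO)-4-methylhex-3-enal
Product: 32 (3RS,6R,7R,8R)-15-(TBDPSO)-3-hydroxy-8-(PMBO)germacra-1(10)E,4Z-dien-12,6-olide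
Conditions: CrCl2 (10 equiv), NiCl2 (cat.), DMSO, rt, 3 mM, slow addition
Reagents that add atoms: none
Why: Intramolecular Nozaki–Hiyama–Kishi reaction, in which a nickel-catalysed alkenylchromium species adds only to the aldehyde under high dilution, closes the ten-membered ring (second ring) at C3–C4 with retention of the Z geometry, and the C3 epimer ratio is not relied upon.

Step 24
Reactants: 32 (3RS,6R,7R,8R)-15-(TBDPSO)-3-hydroxy-8-(PMBO)germacra-1(10)E,4Z-dien-12,6-olide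
Product: 33 (6R,7R,8R)-15-(TBDPSO)-8-(PMBO)-3-oxogermacra-1(10)E,4Z-dien-12,6-olide
Conditions: Dess–Martin periodinane, NaHCO3, CH2Cl2, 0 °C
Reagents that add atoms: none
Why: Dess–Martin oxidation of the allylic alcohols converges both C3 epimers to one enone under neutral conditions that do not move the β,γ-olefin.

Step 25
Reactants: 33 (6R,7R,8R)-15-(TBDPSO)-8-(PMBO)-3-oxogermacra-1(10)E,4Z-dien-12,6-olide
Product: 34 (3S,6R,7R,8R)-15-(TBDPSO)-3-hydroxy-8-(PMBO)germacra-1(10)E,4Z-dien-12,6-olide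
Conditions: (R)-2-methyl-CBS-oxazaborolidine (0.2 equiv), catecholborane, toluene, −78 °C
Reagents that add atoms: none
Why: Corey–Bakshi–Shibata reduction binds the enone with the fully substituted alkenyl carbon as the large group and delivers hydride to the face that gives the (3S)-allylic alcohol under reagent control.

Step 26
Reactants: 34 (3S,6R,7R,8R)-15-(TBDPSO)-3-hydroxy-8-(PMBO)germacra-1(10)E,4Z-dien-12,6-olide
Product: 35 (3S,6R,7R,8R)-15-(TBDPSO)-3-(TBSO)-8-(PMBO)germacra-1(10)E,4Z-dien-12,6-olide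
Conditions: TBSOTf, 2,6-lutidine, CH2Cl2, −78 °C
Reagents that add atoms: tert-butyldimethylsilyl trifluoromethanesulfonate, CC(C)(C)[Si](C)(C)OS(=O)(=O)C(F)(F)F
Why: Silyl ether formation with the silyl triflate protects the hindered secondary C3 hydroxyl before enolate chemistry and acylation.

Step 27
Reactants: 35 (3S,6R,7R,8R)-15-(TBDPSO)-3-(TBSO)-8-(PMBO)germacra-1(10)E,4Z-dien-12,6-olide
Product: 39 (3S,6R,7R,8R)-15-(TBDPSO)-3-(TBSO)-8-(PMBO)germacra-1(10)E,4Z,11(13)-trien-12,6-olide, via lithium enolate 36 (not isolated), via Mannich base 37 (not isolated), via ammonium iodide 38 (not isolated)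
Conditions: LiN(CHMe2)2, THF, −78 °C; Me2N=CH2 iodide, −78 °C to rt; then MeI, MeOH, rt; then NaHCO3 (aq.), CH2Cl2, rt
Reagents that add atoms: N,N-dimethylmethyleneiminium iodide (Eschenmoser's salt), C=[N+](C)C.[I-]
Why: Eschenmoser aminomethylation of the lactone enolate (trans to the C8 branch), N-methylation and base-induced β-elimination of trimethylamine install the C11=C13 methylene, and the transient C11 centre is destroyed.

Step 28
Reactants: 39 (3S,6R,7R,8R)-15-(TBDPSO)-3-(TBSO)-8-(PMBO)germacra-1(10)E,4Z,11(13)-trien-12,6-olide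
Product: 40 (3S,6R,7R,8R)-15-(TBDPSO)-3-(TBSO)-8-hydroxygermacra-1(10)E,4Z,11(13)-trien-12,6-olide
Conditions: DDQ, CH2Cl2/pH 7 buffer, 0 °C
Reagents that add atoms: none
Why: Oxidative PMB ether cleavage by DDQ through the benzylic oxocarbenium ion frees only the C8 hydroxyl.

Step 29
Reactants: 40 (3S,6R,7R,8R)-15-(TBDPSO)-3-(TBSO)-8-hydroxygermacra-1(10)E,4Z,11(13)-trien-12,6-olide; 2 (2S)-2-methylbutanoic acid
Product: 41 (3S,6R,7R,8R)-15-(TBDPSO)-3-(TBSO)-8-[(2S)-2-methylbutanoyloxy]germacra-1(10)E,4Z,11(13)-trien-12,6-olide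
Conditions: DCC, DMAP, CH2Cl2, 0 °C to rt
Reagents that add atoms: none
Why: Steglich esterification acylates the only free hydroxyl with retention at C8 and at the acid α-centre.

Step 30
Reactants: 41 (3S,6R,7R,8R)-15-(TBDPSO)-3-(TBSO)-8-[(2S)-2-methylbutanoyloxy]germacra-1(10)E,4Z,11(13)-trien-12,6-olide
Product: 42 (3S,6R,7R,8R)-3,15-dihydroxy-8-[(2S)-2-methylbutanoyloxy]germacra-1(10)E,4Z,11(13)-trien-12,6-olide
Conditions: Bu4NF, AcOH, THF, 0 °C to rt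
Reagents that add atoms: none
Why: Acetic acid-buffered fluoride desilylation removes both silyl ethers without harming the α-methylene lactone or the ester.

Step 31
Reactants: 42 (3S,6R,7R,8R)-3,15-dihydroxy-8-[(2S)-2-methylbutanoyloxy]germacra-1(10)E,4Z,11(13)-trien-12,6-olide
Product: 43 (1R,3S,6R,7R,8R,10R)-1,10-epoxy-3,15-dihydroxy-8-[(2S)-2-methylbutanoyloxy]germacra-4Z,11(13)-dien-12,6-olide (CNP0267576.2)
Conditions: mCPBA, NaHCO3, CH2Cl2, 0 °C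
Reagents that add atoms: 3-chloroperoxybenzoic acid, OOC(=O)c1cccc(Cl)c1
Why: Prilezhaev epoxidation picks the strained, electron-rich E-1(10) olefin over the Z-olefin (deactivated by three allylic oxygens) and the acrylate, and is expected to attack its exposed outer face in the conformer with C14 syn to H-6, giving the trans (1R,10R)-oxirane (third ring) by stereospecific syn addition.

**Compound list**

1 | (2E)-2-methylbut-2-enoic acid (tiglic acid) | C/C=C(\C)C(=O)O | starting material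
2 | (2S)-2-methylbutanoic acid | CC[C@H](C)C(=O)O | intermediate
3 | prop-2-yn-1-ol | C#CCO | starting material
4 | tert-butyl(diphenyl)(prop-2-yn-1-yloxy)silane | C#CCO[Si](c1ccccc1)(c1ccccc1)C(C)(C)C | intermediate
5 | ethyl 4-chloro-3-oxobutanoate | CCOC(=O)CC(=O)CCl | starting material
6 | ethyl (3S)-4-chloro-3-hydroxybutanoate | CCOC(=O)C[C@H](O)CCl | intermediate
7 | ethyl 2-[(2S)-oxiran-2-yl]acetate | CCOC(=O)C[C@H]1CO1 | intermediate
8 | ethyl (3R)-3-hydroxy-6-(trimethylsilyl)hex-5-ynoate | CCOC(=O)C[C@H](O)CC#C[Si](C)(C)C | intermediate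
9 | dilithium salt of 8 (C3 alkoxide, E ester enolate) | CCO/C(O[Li])=C/[C@H](O[Li])CC#C[Si](C)(C)C | intermediate
10 | ethyl (2R,3R)-3-hydroxy-2-(prop-2-en-1-yl)-6-(trimethylsilyl)hex-5-ynoate | CCOC(=O)[C@H](CC=C)[C@H](O)CC#C[Si](C)(C)C | intermediate
11 | (2S,3R)-2-(prop-2-en-1-yl)-6-(trimethylsilyl)hex-5-yne-1,3-diol | OC[C@H](CC=C)[C@H](O)CC#C[Si](C)(C)C | intermediate
12 | (2S,4R,5S)-2-(4-methoxyphenyl)-5-(prop-2-en-1-yl)-4-[3-(trimethylsilyl)prop-2-yn-1-yl]-1,3-dioxane | C[Si](C)(C)C#CC[C@H]1O[C@@H](c2ccc(OC)cc2)OC[C@@H]1CC=C | intermediate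
13 | 2-{(2S,4R,5S)-2-(4-methoxyphenyl)-4-[3-(trimethylsilyl)prop-2-yn-1-yl]-1,3-dioxan-5-yl}acetaldehyde | C[Si](C)(C)C#CC[C@H]1O[C@@H](c2ccc(OC)cc2)OC[C@@H]1CC=O | intermediate
14 | 2-[(2S,4R,5S)-2-(4-methoxyphenyl)-4-(prop-2-yn-1-yl)-1,3-dioxan-5-yl]ethan-1-ol | C#CC[C@H]1O[C@@H](c2ccc(OC)cc2)OC[C@@H]1CCO | intermediate
15 | tert-butyl{2-[(2S,4R,5S)-2-(4-methoxyphenyl)-4-(prop-2-yn-1-yl)-1,3-dioxan-5-yl]ethoxy}dimethylsilane | C#CC[C@H]1O[C@@H](c2ccc(OC)cc2)OC[C@@H]1CCO[Si](C)(C)C(C)(C)C | intermediate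
16 | (2S,3R)-2-[2-(TBSO)ethyl]-3-(PMBO)hex-5-yn-1-ol | C#CC[C@@H](OCc1ccc(OC)cc1)[C@@H](CCO[Si](C)(C)C(C)(C)C)CO | intermediate
17 | (2S,3R)-2-[2-(TBSO)ethyl]-3-(PMBO)-1-(TESO)hex-5-yne | C#CC[C@@H](OCc1ccc(OC)cc1)[C@@H](CCO[Si](C)(C)C(C)(C)C)CO[Si](CC)(CC)CC | intermediate
18 | dimethyl[(1E,4R,5S)-7-(TBSO)-4-(PMBO)-2-methyl-5-[(TESO)methyl]hept-1-en-1-yl]alane | C[Al](C)/C=C(\C)C[C@@H](OCc1ccc(OC)cc1)[C@@H](CCO[Si](C)(C)C(C)(C)C)CO[Si](CC)(CC)CC | intermediate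
19 | lithium butyl(dimethyl)[(1E,4R,5S)-7-(TBSO)-4-(PMBO)-2-methyl-5-[(TESO)methyl]hept-1-en-1-yl]alanate | [Li+].CCCC[Al-](C)(C)/C=C(\C)C[C@@H](OCc1ccc(OC)cc1)[C@@H](CCO[Si](C)(C)C(C)(C)C)CO[Si](CC)(CC)CC | intermediate
20 | (3E,6R,7S)-7-[2-(TBSO)ethyl]-6-(PMBO)-4-methyl-8-(TESO)oct-3-en-1-ol | OCC/C=C(\C)C[C@@H](OCc1ccc(OC)cc1)[C@@H](CCO[Si](C)(C)C(C)(C)C)CO[Si](CC)(CC)CC | intermediate
21 | (3E,6R,7S)-1-(TBSO)-7-[2-(TBSO)ethyl]-6-(PMBO)-4-methyl-8-(TESO)oct-3-ene | CC(C)(C)[Si](C)(C)OCC/C=C(\C)C[C@@H](OCc1ccc(OC)cc1)[C@@H](CCO[Si](C)(C)C(C)(C)C)CO[Si](CC)(CC)CC | intermediate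
22 | (2S,3R,5E)-8-(TBSO)-2-[2-(TBSO)ethyl]-3-(PMBO)-5-methyloct-5-en-1-ol | CC(C)(C)[Si](C)(C)OCC/C=C(\C)C[C@@H](OCc1ccc(OC)cc1)[C@@H](CCO[Si](C)(C)C(C)(C)C)CO | intermediate
23 | (2R,3R,5E)-8-(TBSO)-2-[2-(TBSO)ethyl]-3-(PMBO)-5-methyloct-5-enal | CC(C)(C)[Si](C)(C)OCC/C=C(\C)C[C@@H](OCc1ccc(OC)cc1)[C@@H](CCO[Si](C)(C)C(C)(C)C)C=O | intermediate
24 | lithium 3-(TBDPSO)prop-1-yn-1-ide | [Li]C#CCO[Si](c1ccccc1)(c1ccccc1)C(C)(C)C | intermediate
25 | (4RS,5S,6R,8E)-1-(TBDPSO)-11-(TBSO)-5-[2-(TBSO)ethyl]-6-(PMBO)-8-methylundec-8-en-2-yn-4-ol | CC(C)(C)[Si](c1ccccc1)(c1ccccc1)OCC#CC(O)[C@H](CCO[Si](C)(C)C(C)(C)C)[C@H](OCc1ccc(OC)cc1)C/C(C)=C/CCO[Si](C)(C)C(C)(C)C | intermediate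
26 | (5R,6R,8E)-1-(TBDPSO)-11-(TBSO)-5-[2-(TBSO)ethyl]-6-(PMBO)-8-methylundec-8-en-2-yn-4-one | CC(C)(C)[Si](c1ccccc1)(c1ccccc1)OCC#CC(=O)[C@H](CCO[Si](C)(C)C(C)(C)C)[C@H](OCc1ccc(OC)cc1)C/C(C)=C/CCO[Si](C)(C)C(C)(C)C | intermediate
27 | (4S,5S,6R,8E)-1-(TBDPSO)-11-(TBSO)-5-[2-(TBSO)ethyl]-6-(PMBO)-8-methylundec-8-en-2-yn-4-ol | CC(C)(C)[Si](c1ccccc1)(c1ccccc1)OCC#C[C@@H](O)[C@H](CCO[Si](C)(C)C(C)(C)C)[C@H](OCc1ccc(OC)cc1)C/C(C)=C/CCO[Si](C)(C)C(C)(C)C | intermediate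
28 | sodium cyclic alkenyl(alkoxy)bis(2-methoxyethoxy)alanate from 27 (Al bound to C4 and to O6) | [Na+].COCCO[Al-]1(OCCOC)O[C@@H]([C@H](CCO[Si](C)(C)C(C)(C)C)[C@H](OCc2ccc(OC)cc2)C/C(C)=C/CCO[Si](C)(C)C(C)(C)C)C=C1CO[Si](c1ccccc1)(c1ccccc1)C(C)(C)C | intermediate
29 | (2Z,4S,5S,6R,8E)-1-(TBDPSO)-11-(TBSO)-5-[2-(TBSO)ethyl]-2-iodo-6-(PMBO)-8-methylundeca-2,8-dien-4-ol | CC(C)(C)[Si](c1ccccc1)(c1ccccc1)OC/C(I)=C/[C@@H](O)[C@H](CCO[Si](C)(C)C(C)(C)C)[C@H](OCc1ccc(OC)cc1)C/C(C)=C/CCO[Si](C)(C)C(C)(C)C | intermediate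
30 | (3E,6R,7S,8S,9Z)-11-(TBDPSO)-7-(2-hydroxyethyl)-10-iodo-6-(PMBO)-4-methylundeca-3,9-diene-1,8-diol | CC(C)(C)[Si](c1ccccc1)(c1ccccc1)OC/C(I)=C/[C@@H](O)[C@H](CCO)[C@H](OCc1ccc(OC)cc1)C/C(C)=C/CCO | intermediate
31 | (3E,6R)-6-{(2S,3R)-2-[(1Z)-3-(TBDPSO)-2-iodoprop-1-en-1-yl]-5-oxooxolan-3-yl}-6-(PMBO)-4-methylhex-3-enal | O=CC/C=C(\C)C[C@@H](OCc1ccc(OC)cc1)[C@H]1CC(=O)O[C@@H]1/C=C(I)/CO[Si](c1ccccc1)(c1ccccc1)C(C)(C)C | intermediate
32 | (3RS,6R,7R,8R)-15-(TBDPSO)-3-hydroxy-8-(PMBO)germacra-1(10)E,4Z-dien-12,6-olide | C1C(=O)O[C@@H]2/C=C(/CO[Si](c3ccccc3)(c3ccccc3)C(C)(C)C)C(O)C/C=C(\C)C[C@@H](OCc3ccc(OC)cc3)[C@@H]12 | intermediate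
33 | (6R,7R,8R)-15-(TBDPSO)-8-(PMBO)-3-oxogermacra-1(10)E,4Z-dien-12,6-olide | C1C(=O)O[C@@H]2/C=C(/CO[Si](c3ccccc3)(c3ccccc3)C(C)(C)C)C(=O)C/C=C(\C)C[C@@H](OCc3ccc(OC)cc3)[C@@H]12 | intermediate
34 | (3S,6R,7R,8R)-15-(TBDPSO)-3-hydroxy-8-(PMBO)germacra-1(10)E,4Z-dien-12,6-olide | C1C(=O)O[C@@H]2/C=C(/CO[Si](c3ccccc3)(c3ccccc3)C(C)(C)C)[C@@H](O)C/C=C(\C)C[C@@H](OCc3ccc(OC)cc3)[C@@H]12 | intermediate
35 | (3S,6R,7R,8R)-15-(TBDPSO)-3-(TBSO)-8-(PMBO)germacra-1(10)E,4Z-dien-12,6-olide | C1C(=O)O[C@@H]2/C=C(/CO[Si](c3ccccc3)(c3ccccc3)C(C)(C)C)[C@@H](O[Si](C)(C)C(C)(C)C)C/C=C(\C)C[C@@H](OCc3ccc(OC)cc3)[C@@H]12 | intermediate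
36 | lithium enolate of 35 (C11=C12–OLi) | C1=C(O[Li])O[C@@H]2/C=C(/CO[Si](c3ccccc3)(c3ccccc3)C(C)(C)C)[C@@H](O[Si](C)(C)C(C)(C)C)C/C=C(\C)C[C@@H](OCc3ccc(OC)cc3)[C@@H]12 | intermediate
37 | (3S,6R,7R,8R,11R)-13-(dimethylamino)-15-(TBDPSO)-3-(TBSO)-8-(PMBO)germacra-1(10)E,4Z-dien-12,6-olide | CN(C)C[C@@H]1C(=O)O[C@@H]2/C=C(/CO[Si](c3ccccc3)(c3ccccc3)C(C)(C)C)[C@@H](O[Si](C)(C)C(C)(C)C)C/C=C(\C)C[C@@H](OCc3ccc(OC)cc3)[C@@H]12 | intermediate
38 | N-methyl quaternary ammonium iodide of 37 | C[N+](C)(C)C[C@@H]1C(=O)O[C@@H]2/C=C(/CO[Si](c3ccccc3)(c3ccccc3)C(C)(C)C)[C@@H](O[Si](C)(C)C(C)(C)C)C/C=C(\C)C[C@@H](OCc3ccc(OC)cc3)[C@@H]12.[I-] | intermediate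
39 | (3S,6R,7R,8R)-15-(TBDPSO)-3-(TBSO)-8-(PMBO)germacra-1(10)E,4Z,11(13)-trien-12,6-olide | C=C1C(=O)O[C@@H]2/C=C(/CO[Si](c3ccccc3)(c3ccccc3)C(C)(C)C)[C@@H](O[Si](C)(C)C(C)(C)C)C/C=C(\C)C[C@@H](OCc3ccc(OC)cc3)[C@@H]12 | intermediate
40 | (3S,6R,7R,8R)-15-(TBDPSO)-3-(TBSO)-8-hydroxygermacra-1(10)E,4Z,11(13)-trien-12,6-olide | C=C1C(=O)O[C@@H]2/C=C(/CO[Si](c3ccccc3)(c3ccccc3)C(C)(C)C)[C@@H](O[Si](C)(C)C(C)(C)C)C/C=C(\C)C[C@@H](O)[C@@H]12 | intermediate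
41 | (3S,6R,7R,8R)-15-(TBDPSO)-3-(TBSO)-8-[(2S)-2-methylbutanoyloxy]germacra-1(10)E,4Z,11(13)-trien-12,6-olide | C=C1C(=O)O[C@@H]2/C=C(/CO[Si](c3ccccc3)(c3ccccc3)C(C)(C)C)[C@@H](O[Si](C)(C)C(C)(C)C)C/C=C(\C)C[C@@H](OC(=O)[C@@H](C)CC)[C@@H]12 | intermediate
42 | (3S,6R,7R,8R)-3,15-dihydroxy-8-[(2S)-2-methylbutanoyloxy]germacra-1(10)E,4Z,11(13)-trien-12,6-olide | C=C1C(=O)O[C@@H]2/C=C(/CO)[C@@H](O)C/C=C(\C)C[C@@H](OC(=O)[C@@H](C)CC)[C@@H]12 | intermediate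
43 | (1R,3S,6R,7R,8R,10R)-1,10-epoxy-3,15-dihydroxy-8-[(2S)-2-methylbutanoyloxy]germacra-4Z,11(13)-dien-12,6-olide (CNP0267576.2) | C=C1C(=O)O[C@@H]2/C=C(/CO)[C@@H](O)C[C@H]3O[C@]3(C)C[C@@H](OC(=O)[C@@H](C)CC)[C@@H]12 | target

**Totals**

Total step count: 31. Longest linear sequence: 29 steps (steps 3 to 31, from 5 to 43).

**Three steps most likely to fail**

Step 23 (ten-membered ring closure). If the chromium-mediated closure gives oligomers or the β,γ-unsaturated aldehyde isomerises, the ring is closed by olefin metathesis instead. The fallback sets out from 27. Reduction with NaAlH2(OCH2CH2OMe)2 and aqueous quench (no iodine) gives the E-allylic alcohol F1. CSA/MeOH gives the triol F2, and TEMPO/PhI(OAc)2 gives the lactone aldehyde F3. Intermolecular CrCl2/NiCl2 coupling of F3 with tert-butyl[(2-bromoprop-2-en-1-yl)oxy]diphenylsilane gives the diene F4 as C3 epimers. Ring-closing metathesis with second-generation Hoveyda–Grubbs catalyst (toluene, 80 °C, 1 mM) expels the allyl silyl ether, the ten-membered ring enforces the Z ring olefin, and the route is rejoined at 32.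

Step 25 (C3 configuration). If the oxazaborolidine cannot override the macrocycle and the 3R alcohol predominates, substrate control is used on purpose and then inverted. The fallback sets out from 33. Luche reduction (NaBH4, CeCl3·7H2O, MeOH, −78 °C) gives the 3R alcohol F5. Mitsunobu inversion (4-nitrobenzoic acid, PPh3, DIAD, THF) gives the 3S 4-nitrobenzoate F6. Mild methanolysis (K2CO3, MeOH, 0 °C) rejoins the route at 34.

Step 31 (face of the epoxidation). If the peracid attacks the other conformer and gives the (1S,10S)-oxirane, oxygen is delivered from a tethered metal alkoxide instead. The fallback sets out from 40, where the C8 hydroxyl is the only free hydroxyl and is homoallylic to C1=C10. VO(acac)2/t-BuOOH (toluene, rt) gives the epoxy alcohol F7. DCC/DMAP esterification with 2 gives the epoxy ester F8. Bu4NF/AcOH rejoins the route at 43.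

Further compounds
F1 | step 23 | (2E,4R,5S,6R,8E)-1-(TBDPSO)-11-(TBSO)-5-[2-(TBSO)ethyl]-6-(PMBO)-8-methylundeca-2,8-dien-4-ol | CC(C)(C)[Si](c1ccccc1)(c1ccccc1)OC/C=C/[C@@H](O)[C@H](CCO[Si](C)(C)C(C)(C)C)[C@H](OCc1ccc(OC)cc1)C/C(C)=C/CCO[Si](C)(C)C(C)(C)C
F2 | step 23 | (3E,6R,7S,8R,9E)-11-(TBDPSO)-7-(2-hydroxyethyl)-6-(PMBO)-4-methylundeca-3,9-diene-1,8-diol | CC(C)(C)[Si](c1ccccc1)(c1ccccc1)OC/C=C/[C@@H](O)[C@H](CCO)[C@H](OCc1ccc(OC)cc1)C/C(C)=C/CCO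
F3 | step 23 | (3E,6R)-6-{(2R,3R)-2-[(1E)-3-(TBDPSO)prop-1-en-1-yl]-5-oxooxolan-3-yl}-6-(PMBO)-4-methylhex-3-enal | O=CC/C=C(\C)C[C@@H](OCc1ccc(OC)cc1)[C@H]1CC(=O)O[C@@H]1/C=C/CO[Si](c1ccccc1)(c1ccccc1)C(C)(C)C
F4 | step 23 | (5E,8R)-8-{(2R,3R)-2-[(1E)-3-(TBDPSO)prop-1-en-1-yl]-5-oxooxolan-3-yl}-2-[(TBDPSO)methyl]-8-(PMBO)-6-methylocta-1,5-dien-3-ol (C3 epimers) | C=C(CO[Si](c1ccccc1)(c1ccccc1)C(C)(C)C)C(O)C/C=C(\C)C[C@@H](OCc1ccc(OC)cc1)[C@H]1CC(=O)O[C@@H]1/C=C/CO[Si](c1ccccc1)(c1ccccc1)C(C)(C)C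
F5 | step 25 | (3R,6R,7R,8R)-15-(TBDPSO)-3-hydroxy-8-(PMBO)germacra-1(10)E,4Z-dien-12,6-olide | C1C(=O)O[C@@H]2/C=C(/CO[Si](c3ccccc3)(c3ccccc3)C(C)(C)C)[C@H](O)C/C=C(\C)C[C@@H](OCc3ccc(OC)cc3)[C@@H]12
F6 | step 25 | (3S,6R,7R,8R)-15-(TBDPSO)-3-(4-nitrobenzoyloxy)-8-(PMBO)germacra-1(10)E,4Z-dien-12,6-olide | C1C(=O)O[C@@H]2/C=C(/CO[Si](c3ccccc3)(c3ccccc3)C(C)(C)C)[C@@H](OC(=O)c3ccc(cc3)[N+](=O)[O-])C/C=C(\C)C[C@@H](OCc3ccc(OC)cc3)[C@@H]12
F7 | step 31 | (1R,3S,6R,7R,8R,10R)-15-(TBDPSO)-3-(TBSO)-1,10-epoxy-8-hydroxygermacra-4Z,11(13)-dien-12,6-olide | C=C1C(=O)O[C@@H]2/C=C(/CO[Si](c3ccccc3)(c3ccccc3)C(C)(C)C)[C@@H](O[Si](C)(C)C(C)(C)C)C[C@H]3O[C@]3(C)C[C@@H](O)[C@@H]12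
F8 | step 31 | (1R,3S,6R,7R,8R,10R)-15-(TBDPSO)-3-(TBSO)-1,10-epoxy-8-[(2S)-2-methylbutanoyloxy]germacra-4Z,11(13)-dien-12,6-olide | C=C1C(=O)O[C@@H]2/C=C(/CO[Si](c3ccccc3)(c3ccccc3)C(C)(C)C)[C@@H](O[Si](C)(C)C(C)(C)C)C[C@H]3O[C@]3(C)C[C@@H](OC(=O)[C@@H](C)CC)[C@@H]12
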